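**Strategy**

The oxolane (O1, C2 aryl, C3 hydroxymethyl, C4 arylmethyl, C5) is disconnected across O1–C5 and C3–C4 into a β-ketoester, which supplies O1, C2 and C3 with its ester carbon as the future CH2OH, and a two-carbon bis-electrophile C4–C5 carrying the 3,4-dimethoxybenzyl group. The feature exploited is the enol latent in the ring: O1 and C3 are the two nucleophilic ends of one 1,3-dicarbonyl. A cinchona-thiourea-catalysed Michael/O-alkylation domino with a (Z)-bromonitroalkene forms both bonds and sets C4; both partners are acyclic and the ketoester is flat at C2 and C3. After radical denitration, C4 steers a syn hydrogenation of C2=C3 to the all-cis triad.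

Key step: step 3

Remark on the chemistry: the target is read as the all-cis (2R,3R,4R) oxolane. The quinine-derived thiourea is assumed to deliver the 4R configuration in step 3; if the sense proves opposite, its quinidine-derived pseudoenantiomer is used with no other change. Compounds 1, 2 and 5 are taken as purchasable.

**Route**

Step 1
Reactants: 1 2-(3,4-dimethoxyphenyl)acetaldehyde; 2 bromonitromethane
Product: 3 1-bromo-3-(3,4-dimethoxyphenyl)-1-nitropropan-2-ol (mixture of diastereomers)
Conditions: NaI (15 mol %), THF, rt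
Reagents that add atoms: none
Why: Henry (nitroaldol) addition of bromonitromethane to the aldehyde under near-neutral iodide catalysis, which should spare the enolisable arylacetaldehyde from self-condensation; both new stereocentres are erased in step 2.

Step 2
Reactants: 3 1-bromo-3-(3,4-dimethoxyphenyl)-1-nitropropan-2-ol
Product: 4 (Z)-4-(3-bromo-3-nitroprop-2-en-1-yl)-1,2-dimethoxybenzene
Conditions: MsCl (1.05 equiv), Et3N (2.1 equiv), CH2Cl2, −40 to 0 °C
Reagents that add atoms: none
Why: Mesylation of the secondary alcohol and E1cB elimination through the highly acidic bromonitromethine should give the conjugated nitroalkene as the thermodynamically preferred Z isomer (bromine cis to the arylmethyl chain), with low temperature and exact base stoichiometry chosen to avoid migration of the double bond toward the arene.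

Step 3
Reactants: 4 (Z)-4-(3-bromo-3-nitroprop-2-en-1-yl)-1,2-dimethoxybenzene; 5 ethyl 3-oxo-3-(3,4,5-trimethoxyphenyl)propanoate
Product: 7 ethyl (4R,5R)-4-[(3,4-dimethoxyphenyl)methyl]-5-nitro-2-(3,4,5-trimethoxyphenyl)-4,5-dihydrofuran-3-carboxylate, via acyclic bromonitro Michael adduct 6 (not isolated)
Conditions: 1-[3,5-bis(trifluoromethyl)phenyl]-3-[(8S,9S)-6'-methoxycinchonan-9-yl]thiourea (10 mol %), K2CO3 (1.0 equiv, solid), CHCl3, −20 °C
Reagents that add atoms: none
Why: The quinuclidine nitrogen of the catalyst deprotonates ketoester 5 while the thiourea hydrogen-bonds the nitro group of 4, so the C3 enolate adds to C4 (Michael addition) to give adduct 6, whose ketone enol oxygen then displaces bromide at C5 in an intramolecular SN2 O-alkylation. The closest known reaction type is the organocatalytic asymmetric domino Michael/alkylation of 1,3-dicarbonyl compounds with (Z)-bromonitroalkenes to trans-2-nitro-2,3-dihydrofurans, a relative of the interrupted Feist-Benary reaction. The one ring closed, the dihydrofuran, forms by 5-exo-tet attack of O1 on C5. C4 is set by the catalyst, which exposes one face of the hydrogen-bonded nitroalkene to the ion-paired enolate; C5 forms trans to the C4 substituent and is erased in step 4, and C3 of 6 becomes planar on ring closure, so all diastereomers of 6 should converge on one product. The step needs O- over C-alkylation (5-exo dihydrofuran over 3-exo nitrocyclopropane), which the acidic aryl ketone enol should secure, and conjugate addition faster than γ-deprotonation of 4, which the low temperature, the weak heterogeneous base and the double activation of the alkene by bromine and nitro should secure.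

Step 4
Reactants: 7 ethyl (4R,5R)-4-[(3,4-dimethoxyphenyl)methyl]-5-nitro-2-(3,4,5-trimethoxyphenyl)-4,5-dihydrofuran-3-carboxylate
Product: 8 ethyl (4R)-4-[(3,4-dimethoxyphenyl)methyl]-2-(3,4,5-trimethoxyphenyl)-4,5-dihydrofuran-3-carboxylate
Conditions: Bu3SnH (1.5 equiv), AIBN (20 mol %), benzene, 80 °C
Reagents that add atoms: none
Why: Radical chain denitration with Bu3SnH, in which the stannyl radical adds to a nitro oxygen and the C5–N bond fragments readily because the C5 radical is stabilised by O1; the neutral, non-ionising conditions are chosen so that loss of nitrous acid to the furan does not compete, and C4 is not involved.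

Step 5
Reactants: 8 ethyl (4R)-4-[(3,4-dimethoxyphenyl)methyl]-2-(3,4,5-trimethoxyphenyl)-4,5-dihydrofuran-3-carboxylate
Product: 9 ethyl (2R,3S,4R)-4-[(3,4-dimethoxyphenyl)methyl]-2-(3,4,5-trimethoxyphenyl)oxolane-3-carboxylate
Conditions: H2 (5 bar), 10% Pd/C, EtOAc, rt
Reagents that add atoms: none
Why: Heterogeneous catalytic hydrogenation should add both hydrogens syn to the face of the nearly planar dihydrofuran opposite the C4 arylmethyl group, placing the C2 aryl and C3 ester groups cis to it and so setting C2 and C3 of the all-cis triad; neutral EtOAc is used to avoid epimerisation at C3 and hydrogenolysis of the benzylic C2–O bond.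

Step 6
Reactants: 9 ethyl (2R,3S,4R)-4-[(3,4-dimethoxyphenyl)methyl]-2-(3,4,5-trimethoxyphenyl)oxolane-3-carboxylate
Product: 10 [(2R,3R,4R)-4-[(3,4-dimethoxyphenyl)methyl]-2-(3,4,5-trimethoxyphenyl)oxolan-3-yl]methanol
Conditions: LiAlH4, THF, 0 °C; then H2O
Reagents that add atoms: none
Why: Ester reduction with LiAlH4 to the primary alcohol is faster than enolisation, so the labile C3 centre of the all-cis ester should be carried through unchanged (the descriptor changes from S to R only through the priority rules); the aryl methyl ethers and the oxolane are inert.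

**Compound list**

1 | 2-(3,4-dimethoxyphenyl)acetaldehyde | COc1ccc(CC=O)cc1OC | starting material
2 | bromonitromethane | [O-][N+](=O)CBr | starting material
3 | 1-bromo-3-(3,4-dimethoxyphenyl)-1-nitropropan-2-ol (diastereomer mixture) | COc1ccc(CC(O)C(Br)[N+](=O)[O-])cc1OC | intermediate
4 | (Z)-4-(3-bromo-3-nitroprop-2-en-1-yl)-1,2-dimethoxybenzene | COc1ccc(C/C=C(\Br)[N+](=O)[O-])cc1OC | intermediate
5 | ethyl 3-oxo-3-(3,4,5-trimethoxyphenyl)propanoate | CCOC(=O)CC(=O)c1cc(OC)c(OC)c(OC)c1 | starting material
6 | ethyl (3R)-4-bromo-3-[(3,4-dimethoxyphenyl)methyl]-4-nitro-2-(3,4,5-trimethoxybenzoyl)butanoate (epimer mixture at C2 and C4 of the chain) | COc1ccc(C[C@H](C(C(=O)OCC)C(=O)c2cc(OC)c(OC)c(OC)c2)C(Br)[N+](=O)[O-])cc1OC | intermediate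
7 | ethyl (4R,5R)-4-[(3,4-dimethoxyphenyl)methyl]-5-nitro-2-(3,4,5-trimethoxyphenyl)-4,5-dihydrofuran-3-carboxylate | COc1ccc(C[C@H]2[C@H]([N+](=O)[O-])OC(c3cc(OC)c(OC)c(OC)c3)=C2C(=O)OCC)cc1OC | intermediate
8 | ethyl (4R)-4-[(3,4-dimethoxyphenyl)methyl]-2-(3,4,5-trimethoxyphenyl)-4,5-dihydrofuran-3-carboxylate | COc1ccc(C[C@H]2COC(c3cc(OC)c(OC)c(OC)c3)=C2C(=O)OCC)cc1OC | intermediate
9 | ethyl (2R,3S,4R)-4-[(3,4-dimethoxyphenyl)methyl]-2-(3,4,5-trimethoxyphenyl)oxolane-3-carboxylate | COc1ccc(C[C@H]2CO[C@@H](c3cc(OC)c(OC)c(OC)c3)[C@H]2C(=O)OCC)cc1OC | intermediate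
10 | [(2R,3R,4R)-4-[(3,4-dimethoxyphenyl)methyl]-2-(3,4,5-trimethoxyphenyl)oxolan-3-yl]methanol | COc1ccc(C[C@H]2CO[C@@H](c3cc(OC)c(OC)c(OC)c3)[C@H]2CO)cc1OC | target

**Step count and risks**

Total step count: 6. Longest linear sequence: 6 steps (1 → 3 → 4 → 7 → 8 → 9 → 10).

Steps most likely to fail:

Step 3. The amine catalyst or the carbonate may move the double bond of 4 out of conjugation with the nitro group by γ-deprotonation at the benzylic CH2, the enolate may close on carbon to a nitrocyclopropane, or facial discrimination may be weak for an aliphatic bromonitroalkene. The fallback separates the two bond formations. It sets out from 1 and 5 and comes back to the route at 7. Aldehyde 1 and nitromethane (catalytic base) should give 1-(3,4-dimethoxyphenyl)-3-nitropropan-2-ol F1, which MsCl and Et3N should dehydrate to (E)-1,2-dimethoxy-4-(3-nitroprop-2-en-1-yl)benzene F2. Conjugate addition of 5 to F2 under the nearly neutral catalysis of NiBr2[(R,R)-N,N'-dibenzylcyclohexane-1,2-diamine]2 in toluene at rt (ligand enantiomer chosen for the 3R adduct) should give ethyl (3R)-3-[(3,4-dimethoxyphenyl)methyl]-4-nitro-2-(3,4,5-trimethoxybenzoyl)butanoate F3. N-Bromosuccinimide and K2CO3 should then brominate the nitronate to 6, which closes to 7 as in the main route.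

Step 4. Thermal or trace-acid loss of nitrous acid across C4–C5 to the aromatic furan, which would erase the C4 stereocentre, may outrun the radical chain. The fallback builds 8 without a nitro group. It sets out from 5 and comes back at 8. N-Bromosuccinimide should convert 5 into ethyl 2-bromo-3-oxo-3-(3,4,5-trimethoxyphenyl)propanoate F4. Photoredox organocatalytic α-alkylation of purchased 3-(3,4-dimethoxyphenyl)propanal with F4 (2-tert-butyl-3,5-dimethylimidazolidin-4-one triflate salt of the enantiomer that gives 3R, Ru(bpy)3Cl2, 2,6-lutidine, DMF, visible light) should give ethyl (3R)-3-[(3,4-dimethoxyphenyl)methyl]-4-oxo-2-(3,4,5-trimethoxybenzoyl)butanoate F5. This is reduced in the same flask with NaBH4 at −78 °C to ethyl (3R)-3-[(3,4-dimethoxyphenyl)methyl]-4-hydroxy-2-(3,4,5-trimethoxybenzoyl)butanoate F6. Catalytic TsOH in toluene over 4 Å molecular sieves should cyclodehydrate F6 to 8.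

Step 5. Hydrogen uptake by the tetrasubstituted push-pull C2=C3 bond may be slow, the benzylic C2–O bond may undergo hydrogenolysis once the ring is saturated, or facial control may be incomplete. The fallback uses carboxylate-directed homogeneous hydrogenation. It sets out from 8 and comes back at 10. LiOH in aqueous THF should give (4R)-4-[(3,4-dimethoxyphenyl)methyl]-2-(3,4,5-trimethoxyphenyl)-4,5-dihydrofuran-3-carboxylic acid F7. Hydrogenation with Ru(OAc)2(BINAP) of the matched ligand enantiomer (H2 50–100 bar, MeOH) should give (2R,3S,4R)-4-[(3,4-dimethoxyphenyl)methyl]-2-(3,4,5-trimethoxyphenyl)oxolane-3-carboxylic acid F8, with the catalyst reinforcing the bias from C4. LiAlH4 in THF then reduces F8 to 10.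

**Further compounds**

F1 | step 3 | 1-(3,4-dimethoxyphenyl)-3-nitropropan-2-ol | COc1ccc(CC(O)C[N+](=O)[O-])cc1OC
F2 | step 3 | (E)-1,2-dimethoxy-4-(3-nitroprop-2-en-1-yl)benzene | COc1ccc(C/C=C/[N+](=O)[O-])cc1OC
F3 | step 3 | ethyl (3R)-3-[(3,4-dimethoxyphenyl)methyl]-4-nitro-2-(3,4,5-trimethoxybenzoyl)butanoate | COc1ccc(C[C@H](C(C(=O)OCC)C(=O)c2cc(OC)c(OC)c(OC)c2)C[N+](=O)[O-])cc1OC
F4 | step 4 | ethyl 2-bromo-3-oxo-3-(3,4,5-trimethoxyphenyl)propanoate | CCOC(=O)C(Br)C(=O)c1cc(OC)c(OC)c(OC)c1
F5 | step 4 | ethyl (3R)-3-[(3,4-dimethoxyphenyl)methyl]-4-oxo-2-(3,4,5-trimethoxybenzoyl)butanoate | COc1ccc(C[C@H](C(C(=O)OCC)C(=O)c2cc(OC)c(OC)c(OC)c2)C=O)cc1OC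
F6 | step 4 | ethyl (3R)-3-[(3,4-dimethoxyphenyl)methyl]-4-hydroxy-2-(3,4,5-trimethoxybenzoyl)butanoate | COc1ccc(C[C@H](C(C(=O)OCC)C(=O)c2cc(OC)c(OC)c(OC)c2)CO)cc1OC
F7 | step 5 | (4R)-4-[(3,4-dimethoxyphenyl)methyl]-2-(3,4,5-trimethoxyphenyl)-4,5-dihydrofuran-3-carboxylic acid | COc1ccc(C[C@H]2COC(c3cc(OC)c(OC)c(OC)c3)=C2C(=O)O)cc1OC
F8 | step 5 | (2R,3S,4R)-4-[(3,4-dimethoxyphenyl)methyl]-2-(3,4,5-trimethoxyphenyl)oxolane-3-carboxylic acid | COc1ccc(C[C@H]2CO[C@@H](c3cc(OC)c(OC)c(OC)c3)[C@H]2C(=O)O)cc1OC
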